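All constants were drawn at random within sensible limits; what happens was integrated by code.

Measure the loss in molar rather than in hours: divide one rate by another and the clock drops out.

| setting | dawn | midnight | autumn | spring |
|---|---|---|---|---|
| free monomer | 0.10 M | 0.10 M | 0.10 M (fed, over 8.00 h) | 0.10 M |
| initiator | 0.5 mol% | 0.5 mol% | 0.5 mol% | 0.5 mol% |
| time | 10 h | 10 h | 10 h |  |
| remark | a tube with plug flow, the mixed feed as stated, residence time 10 h | everything together in a closed stirred flask, run for 10 h | a stirred flask in which free monomer is dosed at a steady rate over 8.00 h without added volume, worked up at 10 h | one stirred flow tank at steady state, fed with the mixture as stated, mean residence time 10 h |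

    free monomer + initiator → living end + monomer in chains (k1 = 4.0 M⁻¹ h⁻¹)
    free monomer + living end → monomer in chains + living end, rate k2*[living end]*[free monomer] (k2 = 5100 M⁻¹ h⁻¹)
    free monomer → uncatalysed product (k3 = 0.25 h⁻¹)

- the stated concentrations are those of everything mixed, before any reaction; amounts are the same in each set-up
- the feed brings no volume worth counting
- run time (dawn): 10 h

- the set-up with the highest amount of monomer in chains at the outlet or at the end, in percent of the free monomer put in ("none" if the first two lie within 2 percentage points) (dawn / midnight / autumn / spring / none)
- amount of monomer in chains at the outlet or at the end, in percent of the free monomer put in, dawn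
- amount of monomer in chains at the outlet or at the end, in percent of the free monomer put in, midnight
- amount of monomer in chains at the outlet or at the end, in percent of the free monomer put in, autumn
- amount of monomer in chains at the outlet or at the end, in percent of the free monomer put in, spring

Take the uncatalysed rate, 0.25 h⁻¹ times free monomer, and divide it by the rate at which initiator is consumed, 4.0 M⁻¹ h⁻¹ times free monomer times initiator. Free monomer and time cancel. Each natural-log unit by which initiator falls therefore costs a fixed amount of free monomer, and I call this amount the toll, the ratio of the two constants, 0.0625 M.

uncatalysed product = toll × s, where s = ln(initiator charged / initiator left)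

Dosing adds free monomer and leaves this ratio untouched, so the toll serves dawn, midnight and autumn. Dawn's tube and midnight's flask follow one history, so they give one number.

Next find s. Living end equals initiator consumed, and dividing chain growth by initiator consumption cancels free monomer again. With 5.00 × 10⁻⁴ M of initiator charged, the growth term has the scale 0.638 M, and the balance for the end of dawn and midnight, taking the free monomer left there as negligible, reads:

free monomer charged = toll × s + growth scale × (s − 1 + e^(−s)) + initiator consumed

Try s = 0.5. The right side gives 0.0994 M, just under the 0.10 M charged, so s lies a shade higher. My reckoning puts uncatalysed product near 31.2% of the charge and monomer in chains near 68.8% for dawn and midnight.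

For autumn, treat free monomer as pseudo-first-order, hold living end at its level for s = 0.5 as a rough assumption, and take the constant 1.25 h⁻¹. On that assumption, the steady dose and the wait after the feed leave about 0.813% free, which gives about 68.2% in chains if what has reacted splits as in dawn. The logarithm does not apply to spring's tank, so my reckoning stops there.

The forecast gives 68.6% for dawn and 68.6% for midnight, 67.7% for autumn and 66.8% for spring, and names none as best, holding that “the living ends build up only slowly”.

The simulation gives 68.6%, 68.6%, 67.9% and 66.8% in that order, and none as best.

Dawn ends with 61% of its initiator left, and the toll turns that into 31.4% of the charge as uncatalysed product, where the flask reads 31.4%. Now take the neighbouring flask, dawn at 0.060 M of free monomer with the loading held. The toll stays 0.0625 M, and 64% of its initiator is left, so the toll gives 0.0276 M, or 45.9% of that smaller charge. That flask reads 45.9% as uncatalysed product and 54.0% as monomer in chains.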